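**Plan**

- Retrosynthesis: the silyl groups on O7 and O4' are removed last. The C8–prenyl bond is traced back to a 5-O-prenyl ether (Claisen then Cope shift through C6). Ring C is cut at C3=C4 (enol ether metathesis) and then at C2–O1 (allylic etherification). This leaves a ring B cinnamyl carbonate and a ring A acetophenone.
- Enabling feature: C4 is a ketone carbon that ring A can carry as a 1-silyloxyvinyl group, C3 is the methylene next to it, and C2 is an allylic carbon bound to O1 of ring A. C3=C4 is therefore a metathesis bond of the six-membered ring C.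
- Forward: ring B receives its 1,1-dimethylallyl group by an aromatic Claisen shift at the benzaldehyde stage, before any stereocentre exists, and is homologated to the cinnamyl carbonate. Ring A is mono-silylated and mono-prenylated. The fragments are joined at C2–O1, the acetyl group is silylated, and ring C (the only ring formed) is closed. Hydrolysis, prenyl migration from O5 to C8 and desilylation complete the route.
- Stereochemistry: C2 is the only stereocentre. It is set as (S) by the chiral iridium phosphoramidite catalyst in the etherification, and no later step breaks a bond to it.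

Key step: step 11

Assumption: the (Sa,Sc,Sc) phosphoramidite is taken to give the (S) ether (CIP order O > aryl > vinyl at C2) by analogy with aryloxide attack on cinnamyl carbonates; this sense is recalled by analogy, not certain, and the mirror-image ligand would be used if it proves opposite.

**Route**

Step 1
Reactants: 1 4-hydroxy-2-methoxybenzaldehyde; 2 prenyl bromide (1-bromo-3-methylbut-2-ene)
Product: 3 2-methoxy-4-[(3-methylbut-2-en-1-yl)oxy]benzaldehyde
Conditions: K2CO3, acetone, reflux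
Reagents that add atoms: none
Why: Williamson etherification of the only phenol, with SN2 attack at the primary allylic bromide giving the unrearranged prenyl ether.

Step 2
Reactants: 3 2-methoxy-4-[(3-methylbut-2-en-1-yl)oxy]benzaldehyde
Product: 5 4-hydroxy-2-methoxy-5-(2-methylbut-3-en-2-yl)benzaldehyde, via ortho dienone 4 (not isolated)
Conditions: EtOH/H2O (4:1), 130 °C, sealed tube
Reagents that add atoms: none
Why: Aromatic Claisen rearrangement ([3,3]) of the aryl prenyl ether should deliver the inverted 1,1-dimethylallyl group to C5, the ortho carbon not flanked by the methoxy group, and dienone 4 then tautomerises; the protic medium accelerates the shift so that it runs below the temperature of the abnormal Claisen pathway.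

Step 3
Reactants: 5 4-hydroxy-2-methoxy-5-(2-methylbut-3-en-2-yl)benzaldehyde
Product: 6 4-[(tert-butyldimethylsilyl)oxy]-2-methoxy-5-(2-methylbut-3-en-2-yl)benzaldehyde
Conditions: TBSCl, imidazole, DMAP (cat.), DMF, rt
Reagents that add atoms: tert-butyldimethylsilyl chloride, CC(C)(C)[Si](C)(C)Cl
Why: Standard phenol silylation; the ortho tert-alkyl group slows it but also shields the resulting aryl silyl ether in the basic steps that follow.

Step 4
Reactants: 6 4-[(tert-butyldimethylsilyl)oxy]-2-methoxy-5-(2-methylbut-3-en-2-yl)benzaldehyde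
Product: 7 ethyl (E)-3-{4-[(tert-butyldimethylsilyl)oxy]-2-methoxy-5-(2-methylbut-3-en-2-yl)phenyl}prop-2-enoate
Conditions: Ph3P=CHCO2Et, toluene, 90 °C
Reagents that add atoms: ethyl (triphenylphosphoranylidene)acetate, CCOC(=O)C=P(c1ccccc1)(c1ccccc1)c1ccccc1
Why: Wittig olefination with a stabilised ylide is E-selective and salt-free, so the aryl silyl ether is not endangered.

Step 5
Reactants: 7 ethyl (E)-3-{4-[(tert-butyldimethylsilyl)oxy]-2-methoxy-5-(2-methylbut-3-en-2-yl)phenyl}prop-2-enoate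
Product: 8 (E)-3-{4-[(tert-butyldimethylsilyl)oxy]-2-methoxy-5-(2-methylbut-3-en-2-yl)phenyl}prop-2-en-1-ol
Conditions: i-Bu2AlH (2.5 equiv), CH2Cl2, −78 °C
Reagents that add atoms: none
Why: 1,2-Reduction of the enoate by i-Bu2AlH gives the allylic alcohol without touching the alkenes or the silyl ether.

Step 6
Reactants: 8 (E)-3-{4-[(tert-butyldimethylsilyl)oxy]-2-methoxy-5-(2-methylbut-3-en-2-yl)phenyl}prop-2-en-1-ol
Product: 9 (E)-3-{4-[(tert-butyldimethylsilyl)oxy]-2-methoxy-5-(2-methylbut-3-en-2-yl)phenyl}prop-2-en-1-yl methyl carbonate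
Conditions: ClCO2Me, pyridine, CH2Cl2, 0 °C
Reagents that add atoms: methyl chloroformate, COC(=O)Cl
Why: Acylation of the primary allylic alcohol gives the linear carbonate that iridium ionises to the allyl complex.

Step 7
Reactants: 10 2,4,6-trihydroxyacetophenone
Product: 11 1-{2,6-dihydroxy-4-[(triisopropylsilyl)oxy]phenyl}ethan-1-one
Conditions: TIPSCl (1.05 equiv), imidazole, DMF, 0 °C
Reagents that add atoms: triisopropylsilyl chloride, CC(C)[Si](Cl)(C(C)C)C(C)C
Why: Silylation is chemoselective for the para hydroxyl, the only one not hydrogen-bonded to the acetyl group.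

Step 8
Reactants: 11 1-{2,6-dihydroxy-4-[(triisopropylsilyl)oxy]phenyl}ethan-1-one; 12 3-methylbut-2-en-1-ol
Product: 13 1-{2-hydroxy-6-[(3-methylbut-2-en-1-yl)oxy]-4-[(triisopropylsilyl)oxy]phenyl}ethan-1-one
Conditions: PPh3, DIAD (1.0 equiv each), THF, 0 °C to rt
Reagents that add atoms: none
Why: Mitsunobu etherification alkylates one of the two equivalent chelated hydroxyls under neutral conditions that spare the aryl silyl ether, and the remaining hydroxyl, now the sole hydrogen-bond donor to the carbonyl, resists a second alkylation.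

Step 9
Reactants: 13 1-{2-hydroxy-6-[(3-methylbut-2-en-1-yl)oxy]-4-[(triisopropylsilyl)oxy]phenyl}ethan-1-one (1.2 equiv); 9 (E)-3-{4-[(tert-butyldimethylsilyl)oxy]-2-methoxy-5-(2-methylbut-3-en-2-yl)phenyl}prop-2-en-1-yl methyl carbonate
Product: 15 1-{2-[((1S)-1-{4-[(tert-butyldimethylsilyl)oxy]-2-methoxy-5-(2-methylbut-3-en-2-yl)phenyl}prop-2-en-1-yl)oxy]-6-[(3-methylbut-2-en-1-yl)oxy]-4-[(triisopropylsilyl)oxy]phenyl}ethan-1-one, via sodium aryloxide 14 (not isolated)
Conditions: NaH, THF, 0 °C; then 9, [Ir(cod)Cl]2 (2 mol%), (Sa,Sc,Sc)-1,1'-binaphthyl-2,2'-diyl N,N-bis[1-(2-methoxyphenyl)ethyl]phosphoramidite (4 mol%, catalyst pre-activated with n-PrNH2), THF, rt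
Reagents that add atoms: none
Why: Iridium-catalysed asymmetric allylic etherification, in which the cyclometallated iridium phosphoramidite ionises the carbonate and the aryloxide attacks the aryl-substituted allyl terminus anti to the metal, so the branched ether forms and the ligand configuration fixes C2 as (S); the bis(2-methoxyphenyl) ligand is chosen because the cinnamyl unit is ortho-substituted.

Step 10
Reactants: 15 1-{2-[((1S)-1-{4-[(tert-butyldimethylsilyl)oxy]-2-methoxy-5-(2-methylbut-3-en-2-yl)phenyl}prop-2-en-1-yl)oxy]-6-[(3-methylbut-2-en-1-yl)oxy]-4-[(triisopropylsilyl)oxy]phenyl}ethan-1-one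
Product: 17 tert-butyl[(1-{2-[((1S)-1-{4-[(tert-butyldimethylsilyl)oxy]-2-methoxy-5-(2-methylbut-3-en-2-yl)phenyl}prop-2-en-1-yl)oxy]-6-[(3-methylbut-2-en-1-yl)oxy]-4-[(triisopropylsilyl)oxy]phenyl}ethenyl)oxy]dimethylsilane, via potassium enolate 16 (not isolated)
Conditions: KN(SiMe3)2 (1.1 equiv), THF, −78 °C; then TBSCl, −78 to 0 °C
Reagents that add atoms: tert-butyldimethylsilyl chloride, CC(C)(C)[Si](C)(C)Cl
Why: Kinetic deprotonation of the methyl ketone and O-silylation of the enolate give the silyl enol ether under basic conditions, avoiding a Lewis-acidic silyl triflate that could ionise the doubly activated C2–O1 bond.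

Step 11
Reactants: 17 tert-butyl[(1-{2-[((1S)-1-{4-[(tert-butyldimethylsilyl)oxy]-2-methoxy-5-(2-methylbut-3-en-2-yl)phenyl}prop-2-en-1-yl)oxy]-6-[(3-methylbut-2-en-1-yl)oxy]-4-[(triisopropylsilyl)oxy]phenyl}ethenyl)oxy]dimethylsilane
Product: 18 (2S)-4-[(tert-butyldimethylsilyl)oxy]-2-{4-[(tert-butyldimethylsilyl)oxy]-2-methoxy-5-(2-methylbut-3-en-2-yl)phenyl}-5-[(3-methylbut-2-en-1-yl)oxy]-7-[(triisopropylsilyl)oxy]-2H-chromene
Conditions: second-generation Grubbs catalyst (H2IMes)(PCy3)Cl2Ru=CHPh (10 mol%, two portions), toluene (0.005 M), 60 °C, argon, dark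
Reagents that add atoms: none
Why: The ruthenium carbene exchanges onto the monosubstituted allyl terminus (C3), adds across the 1-silyloxyvinyl group to a ruthenacyclobutane and cycloreverts, forming C3=C4 and releasing ethylene. The closest known reactions are ring-closing metathesis of silyl enol ethers with terminal alkenes to cyclic silyl enol ethers (including the closure of N-allyl-2-(1-silyloxyvinyl)anilines to 4-silyloxy-1,2-dihydroquinolines) and of ortho-vinyl aryl allyl ethers to 2H-chromenes. Ring C closes as a six-membered ring (O1, C2, C3, C4, C4a, C8a) with both alkene carbons inside the ring. No stereocentre is formed and no bond to C2 is broken; the neutral conditions, 60 °C and exclusion of light are chosen to avoid ionisation, a [3,3] shift of the allyl aryl ether and electrocyclic opening of the 2H-chromene. Of the four alkenes, the carbene should load first on the allyl terminus, because the 1,1-dimethylallyl vinyl group sits on a quaternary carbon with no partner in reach and the O-prenyl alkene is trisubstituted. The O-prenyl ether could in principle close a different six-membered ring onto the same enol ether, and only the slower loading on that alkene together with high dilution guards against it.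

Step 12
Reactants: 18 (2S)-4-[(tert-butyldimethylsilyl)oxy]-2-{4-[(tert-butyldimethylsilyl)oxy]-2-methoxy-5-(2-methylbut-3-en-2-yl)phenyl}-5-[(3-methylbut-2-en-1-yl)oxy]-7-[(triisopropylsilyl)oxy]-2H-chromene
Product: 19 (2S)-2-{4-[(tert-butyldimethylsilyl)oxy]-2-methoxy-5-(2-methylbut-3-en-2-yl)phenyl}-5-[(3-methylbut-2-en-1-yl)oxy]-7-[(triisopropylsilyl)oxy]chroman-4-one
Conditions: 0.5 M aq. HCl, THF, 0 °C, short reaction time
Reagents that add atoms: none
Why: Acid hydrolysis of the silyl enol ether (protonation at C3, loss of silanol) should reveal the C4 ketone faster than dilute acid attacks the aryl silyl ethers, the prenyl ether or the C2–O1 bond, and C3 becomes a methylene so no stereocentre arises.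

Step 13
Reactants: 19 (2S)-2-{4-[(tert-butyldimethylsilyl)oxy]-2-methoxy-5-(2-methylbut-3-en-2-yl)phenyl}-5-[(3-methylbut-2-en-1-yl)oxy]-7-[(triisopropylsilyl)oxy]chroman-4-one
Product: 22 (2S)-2-{4-[(tert-butyldimethylsilyl)oxy]-2-methoxy-5-(2-methylbut-3-en-2-yl)phenyl}-5-hydroxy-8-(3-methylbut-2-en-1-yl)-7-[(triisopropylsilyl)oxy]chroman-4-one, via C6 dienone 20 (not isolated), via C8 dienone 21 (not isolated)
Conditions: Eu(fod)3 (10 mol%), CHCl3, 60 °C
Reagents that add atoms: none
Why: Eu(fod)3 chelated between the C4 carbonyl and O5 should trigger the Claisen shift of the prenyl group to C6, and a Cope shift should then carry it from the crowded dienone 20 to C8 as a normal prenyl group (dienone 21), which aromatises to the chelated 5-phenol; this Claisen–Cope cascade is known for 5-O-prenylflavanones.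

Step 14
Reactants: 22 (2S)-2-{4-[(tert-butyldimethylsilyl)oxy]-2-methoxy-5-(2-methylbut-3-en-2-yl)phenyl}-5-hydroxy-8-(3-methylbut-2-en-1-yl)-7-[(triisopropylsilyl)oxy]chroman-4-one
Product: 23 (2S)-5,7-dihydroxy-2-[4-hydroxy-2-methoxy-5-(2-methylbut-3-en-2-yl)phenyl]-8-(3-methylbut-2-en-1-yl)chroman-4-one (CNP0308136.1)
Conditions: Bu4NF/AcOH (1:1, 2.5 equiv), THF, 0 °C
Reagents that add atoms: none
Why: Fluoride cleaves both aryl silyl ethers, and the acetic acid buffer keeps the medium from becoming basic enough to open ring C by retro-oxa-Michael reaction, which would racemise C2.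

**Compound list**

In the names below, Ar stands for 4-[(tert-butyldimethylsilyl)oxy]-2-methoxy-5-(2-methylbut-3-en-2-yl)phenyl.

1 | 4-hydroxy-2-methoxybenzaldehyde | COc1cc(O)ccc1C=O | starting material
2 | prenyl bromide (1-bromo-3-methylbut-2-ene) | CC(C)=CCBr | starting material
3 | 2-methoxy-4-[(3-methylbut-2-en-1-yl)oxy]benzaldehyde | COc1cc(OCC=C(C)C)ccc1C=O | intermediate
4 | 4-formyl-3-methoxy-6-(2-methylbut-3-en-2-yl)cyclohexa-2,4-dien-1-one (ortho dienone, not isolated) | C=CC(C)(C)C1C=C(C=O)C(OC)=CC1=O | intermediate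
5 | 4-hydroxy-2-methoxy-5-(2-methylbut-3-en-2-yl)benzaldehyde | COc1cc(O)c(C(C)(C)C=C)cc1C=O | intermediate
6 | 4-[(tert-butyldimethylsilyl)oxy]-2-methoxy-5-(2-methylbut-3-en-2-yl)benzaldehyde | COc1cc(O[Si](C)(C)C(C)(C)C)c(C(C)(C)C=C)cc1C=O | intermediate
7 | ethyl (E)-3-Ar-prop-2-enoate | CCOC(=O)/C=C/c1cc(C(C)(C)C=C)c(O[Si](C)(C)C(C)(C)C)cc1OC | intermediate
8 | (E)-3-Ar-prop-2-en-1-ol | OC/C=C/c1cc(C(C)(C)C=C)c(O[Si](C)(C)C(C)(C)C)cc1OC | intermediate
9 | (E)-3-Ar-prop-2-en-1-yl methyl carbonate | COC(=O)OC/C=C/c1cc(C(C)(C)C=C)c(O[Si](C)(C)C(C)(C)C)cc1OC | intermediate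
10 | 2,4,6-trihydroxyacetophenone | CC(=O)c1c(O)cc(O)cc1O | starting material
11 | 1-{2,6-dihydroxy-4-[(triisopropylsilyl)oxy]phenyl}ethan-1-one | CC(=O)c1c(O)cc(O[Si](C(C)C)(C(C)C)C(C)C)cc1O | intermediate
12 | 3-methylbut-2-en-1-ol | CC(C)=CCO | starting material
13 | 1-{2-hydroxy-6-[(3-methylbut-2-en-1-yl)oxy]-4-[(triisopropylsilyl)oxy]phenyl}ethan-1-one | CC(=O)c1c(O)cc(O[Si](C(C)C)(C(C)C)C(C)C)cc1OCC=C(C)C | intermediate
14 | sodium 2-acetyl-3-[(3-methylbut-2-en-1-yl)oxy]-5-[(triisopropylsilyl)oxy]phenolate (not isolated) | CC(=O)c1c([O-])cc(O[Si](C(C)C)(C(C)C)C(C)C)cc1OCC=C(C)C.[Na+] | intermediate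
15 | 1-{2-[((1S)-1-Ar-prop-2-en-1-yl)oxy]-6-[(3-methylbut-2-en-1-yl)oxy]-4-[(triisopropylsilyl)oxy]phenyl}ethan-1-one | CC(=O)c1c(OCC=C(C)C)cc(O[Si](C(C)C)(C(C)C)C(C)C)cc1O[C@@H](C=C)c1cc(C(C)(C)C=C)c(O[Si](C)(C)C(C)(C)C)cc1OC | intermediate
16 | potassium enolate of 15 (not isolated) | [K+].[O-]C(=C)c1c(OCC=C(C)C)cc(O[Si](C(C)C)(C(C)C)C(C)C)cc1O[C@@H](C=C)c1cc(C(C)(C)C=C)c(O[Si](C)(C)C(C)(C)C)cc1OC | intermediate
17 | tert-butyl[(1-{2-[((1S)-1-Ar-prop-2-en-1-yl)oxy]-6-[(3-methylbut-2-en-1-yl)oxy]-4-[(triisopropylsilyl)oxy]phenyl}ethenyl)oxy]dimethylsilane | C=C(O[Si](C)(C)C(C)(C)C)c1c(OCC=C(C)C)cc(O[Si](C(C)C)(C(C)C)C(C)C)cc1O[C@@H](C=C)c1cc(C(C)(C)C=C)c(O[Si](C)(C)C(C)(C)C)cc1OC | intermediate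
18 | (2S)-2-Ar-4-[(tert-butyldimethylsilyl)oxy]-5-[(3-methylbut-2-en-1-yl)oxy]-7-[(triisopropylsilyl)oxy]-2H-chromene | CC(C)=CCOc1cc(O[Si](C(C)C)(C(C)C)C(C)C)cc2O[C@H](c3cc(C(C)(C)C=C)c(O[Si](C)(C)C(C)(C)C)cc3OC)C=C(O[Si](C)(C)C(C)(C)C)c12 | intermediate
19 | (2S)-2-Ar-5-[(3-methylbut-2-en-1-yl)oxy]-7-[(triisopropylsilyl)oxy]chroman-4-one | CC(C)=CCOc1cc(O[Si](C(C)C)(C(C)C)C(C)C)cc2O[C@H](c3cc(C(C)(C)C=C)c(O[Si](C)(C)C(C)(C)C)cc3OC)CC(=O)c12 | intermediate
20 | (2S)-2-Ar-6-(2-methylbut-3-en-2-yl)-7-[(triisopropylsilyl)oxy]-2,3-dihydro-4H-chromene-4,5(6H)-dione (C6 dienone, not isolated) | C=CC(C)(C)C1C(=O)C2=C(C=C1O[Si](C(C)C)(C(C)C)C(C)C)O[C@H](c3cc(C(C)(C)C=C)c(O[Si](C)(C)C(C)(C)C)cc3OC)CC2=O | intermediate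
21 | (2S)-2-Ar-8-(3-methylbut-2-en-1-yl)-7-[(triisopropylsilyl)oxy]-2,3-dihydro-4H-chromene-4,5(8H)-dione (C8 dienone, not isolated) | CC(C)=CCC1C(O[Si](C(C)C)(C(C)C)C(C)C)=CC(=O)C2=C1O[C@H](c3cc(C(C)(C)C=C)c(O[Si](C)(C)C(C)(C)C)cc3OC)CC2=O | intermediate
22 | (2S)-2-Ar-5-hydroxy-8-(3-methylbut-2-en-1-yl)-7-[(triisopropylsilyl)oxy]chroman-4-one | CC(C)=CCc1c(O[Si](C(C)C)(C(C)C)C(C)C)cc(O)c2C(=O)C[C@@H](c3cc(C(C)(C)C=C)c(O[Si](C)(C)C(C)(C)C)cc3OC)Oc12 | intermediate
23 | (2S)-5,7-dihydroxy-2-[4-hydroxy-2-methoxy-5-(2-methylbut-3-en-2-yl)phenyl]-8-(3-methylbut-2-en-1-yl)chroman-4-one | C=CC(C)(C)c1cc([C@@H]2CC(=O)c3c(O)cc(O)c(CC=C(C)C)c3O2)c(OC)cc1O | target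

**Step count and risks**

Total step count: 14. Longest linear sequence: 12 steps (steps 1–6 and 9–14, from 1 to 23); ring A enters through the two-step branch of steps 7 and 8.

Steps most likely to fail:

1. Step 11. The carbene may migrate onto the O-prenyl alkene and close the other six-membered ring onto the same enol ether with loss of isobutene, the prenyl group may be scrambled by cross-metathesis, or the hindered enol ether may close too slowly.
Fallback: the prenyl ether is kept out of the metathesis substrate. Setting out from diol 11 and carbonate 9, the iridium-catalysed etherification of step 9, run on the monosodium salt of 11 in excess, should give the (S)-allyl aryl ether phenol F1. Double silylation (KN(SiMe3)2, 2.2 equiv, then Et3SiCl) would give the bis(triethylsilyl) enol ether F2, in which only the allyl terminus and the enol ether can form a ring. The same metathesis would give the chromene F3. Dilute aqueous HCl in THF should remove both triethylsilyl groups while the triisopropylsilyl and the hindered tert-butyldimethylsilyl ethers stay, giving the 5-hydroxyflavanone F4. Mitsunobu prenylation of its chelated 5-hydroxyl with 12 (PPh3, DIAD) returns to the route at 19.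

2. Step 9. The electron-rich aryloxide may attack through carbon, the ortho-methoxy cinnamyl unit may give poor branched selectivity or ee, the catalyst may re-ionise the product ether (isomerisation to the linear ether and racemisation), and the methoxide by-product may attack the aryl silyl ethers.
Fallback: an enantioconvergent copper-catalysed propargylic etherification followed by semi-hydrogenation. Setting out from aldehyde 6, addition of HC≡CMgBr in THF would give the racemic propargylic alcohol F5, and Ac2O/pyridine/DMAP its acetate F6. Reaction of F6 with phenol 13 under (CuOTf)2·C6H6, a chiral 2,6-bis(oxazolinyl)pyridine ligand (the antipode that gives the (S) ether) and i-Pr2NEt should give, through a copper allenylidene, the (S)-propargyl aryl ether F7. Semi-hydrogenation of its terminal alkyne (H2, Pd/CaCO3 poisoned with Pb(OAc)2, quinoline) returns to the route at 15.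

3. Step 13. The cascade may stop after the first shift if dienone 20 enolises faster than the Cope shift (giving the C6 1,1-dimethylallyl isomer), and europium-assisted ionisation of C2–O1, favoured by the electron-rich silyloxy-substituted ring B, may erode the ee.
Fallback: the end game is reordered so that the rearrangement runs on an acyl-protected, less ionisable substrate of the kind for which the cascade is established. Setting out from 19, Bu4NF/AcOH would give the diol F8, and Ac2O/pyridine/DMAP its diacetate F9. Eu(fod)3 in CHCl3 at 60 °C should then give the 8-prenyl-5-hydroxy diacetate F10. Neutral deacetylation (NH4OAc, aqueous MeOH, rt) returns to the route at the target 23.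

Further compounds
F1 | step 11 | 1-{2-hydroxy-6-[((1S)-1-Ar-prop-2-en-1-yl)oxy]-4-[(triisopropylsilyl)oxy]phenyl}ethan-1-one | CC(=O)c1c(O)cc(O[Si](C(C)C)(C(C)C)C(C)C)cc1O[C@@H](C=C)c1cc(C(C)(C)C=C)c(O[Si](C)(C)C(C)(C)C)cc1OC
F2 | step 11 | triethyl[(1-{2-[((1S)-1-Ar-prop-2-en-1-yl)oxy]-6-[(triethylsilyl)oxy]-4-[(triisopropylsilyl)oxy]phenyl}ethenyl)oxy]silane | C=C(O[Si](CC)(CC)CC)c1c(O[Si](CC)(CC)CC)cc(O[Si](C(C)C)(C(C)C)C(C)C)cc1O[C@@H](C=C)c1cc(C(C)(C)C=C)c(O[Si](C)(C)C(C)(C)C)cc1OC
F3 | step 11 | (2S)-2-Ar-4,5-bis[(triethylsilyl)oxy]-7-[(triisopropylsilyl)oxy]-2H-chromene | CC[Si](CC)(CC)Oc1cc(O[Si](C(C)C)(C(C)C)C(C)C)cc2O[C@H](c3cc(C(C)(C)C=C)c(O[Si](C)(C)C(C)(C)C)cc3OC)C=C(O[Si](CC)(CC)CC)c12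
F4 | step 11 | (2S)-2-Ar-5-hydroxy-7-[(triisopropylsilyl)oxy]chroman-4-one | Oc1cc(O[Si](C(C)C)(C(C)C)C(C)C)cc2O[C@H](c3cc(C(C)(C)C=C)c(O[Si](C)(C)C(C)(C)C)cc3OC)CC(=O)c12
F5 | step 9 | racemic 1-Ar-prop-2-yn-1-ol | C#CC(O)c1cc(C(C)(C)C=C)c(O[Si](C)(C)C(C)(C)C)cc1OC
F6 | step 9 | racemic 1-Ar-prop-2-yn-1-yl acetate | C#CC(OC(C)=O)c1cc(C(C)(C)C=C)c(O[Si](C)(C)C(C)(C)C)cc1OC
F7 | step 9 | 1-{2-[((1S)-1-Ar-prop-2-yn-1-yl)oxy]-6-[(3-methylbut-2-en-1-yl)oxy]-4-[(triisopropylsilyl)oxy]phenyl}ethan-1-one | CC(=O)c1c(OCC=C(C)C)cc(O[Si](C(C)C)(C(C)C)C(C)C)cc1O[C@@H](C#C)c1cc(C(C)(C)C=C)c(O[Si](C)(C)C(C)(C)C)cc1OC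
F8 | step 13 | (2S)-7-hydroxy-2-[4-hydroxy-2-methoxy-5-(2-methylbut-3-en-2-yl)phenyl]-5-[(3-methylbut-2-en-1-yl)oxy]chroman-4-one | CC(C)=CCOc1cc(O)cc2O[C@H](c3cc(C(C)(C)C=C)c(O)cc3OC)CC(=O)c12
F9 | step 13 | (2S)-7-acetoxy-2-[4-acetoxy-2-methoxy-5-(2-methylbut-3-en-2-yl)phenyl]-5-[(3-methylbut-2-en-1-yl)oxy]chroman-4-one | CC(C)=CCOc1cc(OC(C)=O)cc2O[C@H](c3cc(C(C)(C)C=C)c(OC(C)=O)cc3OC)CC(=O)c12
F10 | step 13 | (2S)-7-acetoxy-2-[4-acetoxy-2-methoxy-5-(2-methylbut-3-en-2-yl)phenyl]-5-hydroxy-8-(3-methylbut-2-en-1-yl)chroman-4-one | CC(C)=CCc1c(OC(C)=O)cc(O)c2C(=O)C[C@@H](c3cc(C(C)(C)C=C)c(OC(C)=O)cc3OC)Oc12
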